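A small charge of E, 0.0030 M in flask epsilon, meets a much larger charge of J, and the books of that flask can be kept one E at a time.

    E + J → E.J (k1 = 0.00405 /M/s)
    E + J → D (k2 = 0.00669 /M/s)
    D → X (k3 = 0.00113 /s)
    J + X → J.X (k4 = 0.00663 /M/s)
    J + J.X → J.J.X (k5 = 0.0143 /M/s)

in all of them: J 0.112 M; time 4.0 h

| run | E |
|---|---|
| epsilon | 0.0030 M |
| zeta | 0.010 M |
| delta | 0.030 M |
| eta | 0.10 M |
| gamma | 0.30 M |

- [J.X] at the end for epsilon, zeta, delta, eta, gamma, in this order
- how the row runs (hardly changes / falls, then rises / falls all the way / rises all the way / rises, then falls)

- "hardly changes" means that all values lie within two and a half points (for a concentration: within two and a half percent of the largest)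
- run time (epsilon): 4.0 h

1. In epsilon, E is the limiting reagent. Each E takes one J and enters one of two accounts. Both steps have the same partners, so the share going to D is φ = 62.3% at any J, and the step to D is faster than the step to E.J. The remaining E stays as E.J, which reacts no further.

2. With J at its charge, the half-lives are 0.170 h for D, 0.259 h for X and 0.120 h for J.X. Each is shorter than the run of 4.0 h, so the D account in epsilon passes through X and J.X into J.J.X, taking up two more J.

3. The books close with n, the J spent per E charged, n = 1 + 2φ = 2.25. J loses a small correction in epsilon, and the fraction of its charge left is 94.0%.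

4. J.X is what remains unpaid in these books, and n does not price that tail. It does give a bill to hold against the J charged. In delta the bill of 0.0675 M is less than the J charged, so J.X can still be passed on, though more slowly as J falls. In eta the bill of 0.225 M is more than the J charged, so J becomes limiting and J.X should stay behind. In gamma, with E at its charge, J has a half-life against E of 0.0598 h, shorter than that of D, so X should arrive late and find little J. This reckoning therefore expects a row that rises, then falls, and gives no values for it.

5. The forecast gave 5.000 × 10⁻⁷ M, 5.000 × 10⁻⁶ M, 2.000 × 10⁻⁴ M, 0.0085 M and 0.0035 M, rises, then falls, holding that “the J runs out and strands J.X at its highest level”. The flasks give 4.32 × 10⁻⁷ M, 4.26 × 10⁻⁶ M, 2.38 × 10⁻⁴ M, 0.0102 M and 0.00269 M, rises, then falls.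

In epsilon, the half-life of J.X by its step to J.J.X, 0.12 h with the other concentrations as charged, is shorter than the run of 4.0 h. At the end of epsilon, J.X stands at 0.0144% of the E charged, beside 62.3% as J.J.X and 37.7% as E.J. J left in epsilon is 94% of its charge, against the 94.0% entered with n. In delta, with 0.030 M charged, n leaves 39.8% of the J, and the flask holds 39.8% after 40.0 h.

All constants are made up, and the outcome is calculated.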